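A direct plan would make the oxirane first and the arene last: 2-bromoallyl alcohol and trimethylsilylacetylene would be coupled (Sonogashira) to enynol A1,
A1 would be epoxidised (Sharpless, Ti(OiPr)4/tartrate) to glycidol A2, which would be isobutyrylated and desilylated to the ethynyloxirane A3,
and A3 would undergo Dötz benzannulation with the carbene complex of zerovalent chromium A4 to the free phenol A5, to be O-tigloylated last.
Weakest would be the benzannulation: five preparative steps and stoichiometric Cr(CO)6 for a benzene ring that can be bought, run on the oxirane that holds the only stereocentre.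
Next, the asymmetric epoxidation of the 1,1-disubstituted enynol: its face selectivity rests on a mnemonic, the titanium medium opens 2,2-disubstituted glycidols, and the small oil cannot be enriched later.
Last, the acylation of A5: a free ortho-hydroxyaryl oxirane ionises or cyclises easily, so this is the step least suited to precious late material.

**Plan of the new route**
The oxirane carbon bonded to the arene (C8) carries two CH2–O arms, the oxirane CH2 (C9) and the isobutyrate CH2 (C10). With the oxirane O–C9 bond cut they are enantiotopic, so the target maps onto an achiral 2-arylpropane-1,2,3-triol.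
Cuts, in retrosynthetic order: oxirane O–C9 (tertiary OH on C8 plus mesylate on C9); acyl C–O of the isobutyrate at C10 (a lipase, serine hydrolase class, with vinyl isobutyrate); acetal; phenol ester; aryl–C8 (lithiated bromophenol plus 2,2-dimethyl-1,3-dioxan-5-one).
The benzene ring is bought. The oxirane is the only ring made and closes in the last step, with both esters in place.
The lipase sets the stereocentre and installs the isobutyrate of the target in one operation, so no asymmetric epoxidation and no chromium are needed. The phenol is esterified four steps before the oxirane exists, so no free ortho-hydroxyaryl oxirane is formed.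

Key step: step 5

Remark on the chemistry: which enantiotopic arm a given lipase acylates cannot be predicted with certainty for this substrate. The route is written for acylation of the pro-R arm of triol 8; the sense is to be confirmed on 10 (for example through its Mosher ester), and the opposite sense is answered by the fallback to step 5.

**Route**

Step 1
Reactants: 1 4-methoxy-3-methylphenol
Product: 2 2-bromo-4-methoxy-5-methylphenol
Conditions: NBS (1.0 equiv), i-Pr2NH (10 mol%), CH2Cl2, 0 °C
Reagents that add atoms: N-bromosuccinimide, O=C1CCC(=O)N1Br
Why: Amine-mediated ortho-bromination of a phenol (electrophilic aromatic substitution); the position para to the hydroxyl is blocked by OMe and, of the two ortho positions, the one between OH and CH3 is hindered, so bromine should enter para to the methyl group.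

Step 2
Reactants: 2 2-bromo-4-methoxy-5-methylphenol; 3 2,2-dimethyl-1,3-dioxan-5-one
Product: 5 5-(2-hydroxy-5-methoxy-4-methylphenyl)-2,2-dimethyl-1,3-dioxan-5-ol, via lithium 2-lithiophenoxide 4 (not isolated)
Conditions: n-BuLi (2.2 equiv), Et2O, 0 °C to rt; then 3 in THF, −78 °C to 0 °C; aq. NH4Cl
Reagents that add atoms: none
Why: Deprotonation of the phenol by the first equivalent of n-BuLi and bromine–lithium exchange by the second give the dianion 4, whose aryllithium adds 1,2 to the ketone of the protected dihydroxyacetone; this forms the aryl–C8 bond and brings in both CH2–O arms as a symmetric acetal without a protecting group on the phenol.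

Step 3
Reactants: 5 5-(2-hydroxy-5-methoxy-4-methylphenyl)-2,2-dimethyl-1,3-dioxan-5-ol; 6 tigloyl chloride [(E)-2-methylbut-2-enoyl chloride]
Product: 7 2-(5-hydroxy-2,2-dimethyl-1,3-dioxan-5-yl)-4-methoxy-5-methylphenyl (E)-2-methylbut-2-enoate
Conditions: 6 (1.1 equiv), pyridine, DMAP (5 mol%), CH2Cl2, 0 °C
Reagents that add atoms: none
Why: Chemoselective O-acylation of the phenol through the acylpyridinium ion, since the tertiary benzylic hydroxyl is too hindered to compete, and pyridine instead of a trialkylamine avoids the vinylketene that would deconjugate the E-alkene.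

Step 4
Reactants: 7 2-(5-hydroxy-2,2-dimethyl-1,3-dioxan-5-yl)-4-methoxy-5-methylphenyl (E)-2-methylbut-2-enoate
Product: 8 4-methoxy-5-methyl-2-(1,2,3-trihydroxypropan-2-yl)phenyl (E)-2-methylbut-2-enoate (achiral triol)
Conditions: AcOH–H2O (4:1), 35 °C; toluene azeotrope
Reagents that add atoms: none
Why: Acid-catalysed hydrolysis of the 1,3-dioxane acetal, mild enough to spare the aryl ester and unlikely to ionise the tertiary benzylic alcohol because the cation would carry two β-oxygen atoms; the product has a mirror plane through the aryl group, C8 and its hydroxyl.

Step 5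
Reactants: 8 4-methoxy-5-methyl-2-(1,2,3-trihydroxypropan-2-yl)phenyl (E)-2-methylbut-2-enoate; 9 vinyl isobutyrate
Product: 10 2-[(2R)-1,2-dihydroxy-3-(isobutyryloxy)propan-2-yl]-4-methoxy-5-methylphenyl (E)-2-methylbut-2-enoate
Conditions: immobilised Burkholderia cepacia lipase (Amano PS-IM), 9 (3 equiv), MTBE–THF (4:1), 25 °C; stopped when 8 is consumed, enzyme filtered off
Reagents that add atoms: none
Why: The active-site serine of the lipase is acylated by vinyl isobutyrate, the vinyl alcohol released tautomerises to acetaldehyde so that the transfer is irreversible, and the acyl-enzyme passes the isobutyryl group to one of the two enantiotopic hydroxymethyl arms of the achiral triol 8. The closest known reaction type is the lipase-catalysed desymmetrising transesterification of prochiral 2,2-disubstituted propane-1,3-diols with vinyl esters. No ring is closed. The only stereocentre of the target, the quaternary carbinol carbon C8, becomes stereogenic in this step, and its configuration is controlled by the chiral binding site of the enzyme, which must place the flat aryl group and the small tertiary hydroxyl in different pockets and so present the pro-R arm to the acyl-serine. The step needs enantiotopic-group selectivity, mono- over bis-acylation and no reaction at the tertiary hydroxyl or the aryl tiglate; these are secured by the size difference between aryl and OH at C8, by the fact that lipases do not acylate tertiary alcohols and turn over hindered α-methyl-α,β-unsaturated aryl esters only slowly, and by the second acylation, which is slower and consumes preferentially the minor enantiomer of the monoester and so should raise the enantiomeric purity of 10. The medium is neutral and anhydrous, so neither isobutyryl migration between the arms nor tigloyl migration from the phenol should occur.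

Step 6
Reactants: 10 2-[(2R)-1,2-dihydroxy-3-(isobutyryloxy)propan-2-yl]-4-methoxy-5-methylphenyl (E)-2-methylbut-2-enoate
Product: 11 2-[(2S)-2-hydroxy-1-(isobutyryloxy)-3-(methylsulfonyloxy)propan-2-yl]-4-methoxy-5-methylphenyl (E)-2-methylbut-2-enoate
Conditions: crude 10 used directly; MsCl (1.2 equiv), pyridine, CH2Cl2, −10 to 0 °C
Reagents that add atoms: methanesulfonyl chloride, CS(=O)(=O)Cl
Why: Selective sulfonylation of the primary hydroxyl (the tertiary one does not react without sulfene formation, which pyridine avoids) in a medium too weakly basic for migration of the isobutyryl group, so the enzyme-set configuration is kept; the descriptor changes from R to S only because CH2OMs outranks CH2O-acyl.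

Step 7
Reactants: 11 2-[(2S)-2-hydroxy-1-(isobutyryloxy)-3-(methylsulfonyloxy)propan-2-yl]-4-methoxy-5-methylphenyl (E)-2-methylbut-2-enoate
Product: 12 (R)-{2-[5-methoxy-4-methyl-2-(tigloyloxy)phenyl]oxiran-2-yl}methyl isobutyrate (target)
Conditions: DBU (1.5 equiv), toluene, 0 °C to rt
Reagents that add atoms: none
Why: Intramolecular Williamson etherification (3-exo-tet) in which the tertiary oxygen displaces the primary mesylate, so no bond to the stereocentre is broken and the configuration is retained (R in the target); this closure should outrun six-ring acyl transfer from the hindered, conjugated aryl tiglate, and the non-nucleophilic amidine in an aprotic solvent leaves both esters alone.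

**Compound list**

1 | 4-methoxy-3-methylphenol | COc1ccc(O)cc1C | starting material
2 | 2-bromo-4-methoxy-5-methylphenol | COc1cc(Br)c(O)cc1C | intermediate
3 | 2,2-dimethyl-1,3-dioxan-5-one | CC1(C)OCC(=O)CO1 | starting material
4 | lithium 2-lithio-4-methoxy-5-methylphenoxide | COc1cc([Li])c(O[Li])cc1C | intermediate (not isolated)
5 | 5-(2-hydroxy-5-methoxy-4-methylphenyl)-2,2-dimethyl-1,3-dioxan-5-ol | COc1cc(c(O)cc1C)C1(O)COC(C)(C)OC1 | intermediate
6 | tigloyl chloride, (E)-2-methylbut-2-enoyl chloride | C/C=C(\C)C(=O)Cl | starting material
7 | 2-(5-hydroxy-2,2-dimethyl-1,3-dioxan-5-yl)-4-methoxy-5-methylphenyl (E)-2-methylbut-2-enoate | C/C=C(\C)C(=O)Oc1cc(C)c(OC)cc1C1(O)COC(C)(C)OC1 | intermediate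
8 | 4-methoxy-5-methyl-2-(1,2,3-trihydroxypropan-2-yl)phenyl (E)-2-methylbut-2-enoate | C/C=C(\C)C(=O)Oc1cc(C)c(OC)cc1C(O)(CO)CO | intermediate
9 | vinyl isobutyrate (ethenyl 2-methylpropanoate) | CC(C)C(=O)OC=C | starting material
10 | 2-[(2R)-1,2-dihydroxy-3-(isobutyryloxy)propan-2-yl]-4-methoxy-5-methylphenyl (E)-2-methylbut-2-enoate | C/C=C(\C)C(=O)Oc1cc(C)c(OC)cc1[C@](O)(COC(=O)C(C)C)CO | intermediate
11 | 2-[(2S)-2-hydroxy-1-(isobutyryloxy)-3-(methylsulfonyloxy)propan-2-yl]-4-methoxy-5-methylphenyl (E)-2-methylbut-2-enoate | C/C=C(\C)C(=O)Oc1cc(C)c(OC)cc1[C@](O)(COC(=O)C(C)C)COS(C)(=O)=O | intermediate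
12 | (R)-{2-[5-methoxy-4-methyl-2-(tigloyloxy)phenyl]oxiran-2-yl}methyl isobutyrate | C/C=C(\C)C(=O)Oc1cc(C)c(OC)cc1[C@]1(COC(=O)C(C)C)CO1 | target

**Count and risks**

Total step count: 7. Longest linear sequence: 7 steps (from 1; compounds 3, 6 and 9 are bought).

Steps most likely to fail:

1. Step 5 (key step): the lipase might acylate the wrong enantiotopic arm or discriminate the two arms poorly. The fallback sets out from 8 and comes back at 10. Both primary hydroxyls of 8 would be esterified with isobutyryl chloride (2.2 equiv, pyridine, CH2Cl2, 0 °C) to the achiral diester 2-[2-hydroxy-1,3-bis(isobutyryloxy)propan-2-yl]-4-methoxy-5-methylphenyl (E)-2-methylbut-2-enoate F1. The lipase would then remove one isobutyrate by alcoholysis with n-butanol in MTBE. Because a lipase cleaves the ester of the arm that it would otherwise acylate, this mode gives the monoester of opposite configuration, and so 10 where direct acylation gives its enantiomer.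

2. Step 7: transfer of the tigloyl group from the phenol oxygen to the tertiary alkoxide through a six-membered transition state, followed by attack of the freed phenoxide on the mesylate, might compete with oxirane closure. The fallback sets out from 10 and comes back at 12, so that step 6 is omitted. It is a Mitsunobu cyclodehydration of the diol (PPh3, diisopropyl azodicarboxylate, toluene, 0 °C to rt): the primary hydroxyl is activated as an alkoxyphosphonium ion and displaced by the neighbouring tertiary hydroxyl with retention at C8, without a sulfonate or a free alkoxide.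

3. Step 2: bromine–lithium exchange on the sparingly soluble lithium phenoxide might stay incomplete, or the dianion might enolise the ketone instead of adding to it. The fallback sets out from 2 and comes back at 5. O-Benzylation (benzyl bromide, K2CO3, acetone, reflux) would give 1-(benzyloxy)-2-bromo-4-methoxy-5-methylbenzene F2. Exchange with n-BuLi (1.05 equiv, THF, −78 °C) would give the soluble monolithium reagent [2-(benzyloxy)-5-methoxy-4-methylphenyl]lithium F3. Addition to 3 would give 5-[2-(benzyloxy)-5-methoxy-4-methylphenyl]-2,2-dimethyl-1,3-dioxan-5-ol F4, and hydrogenolysis (H2, Pd/C, EtOAc) would give 5.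

**Further compounds**

F1 | step 5 | 2-[2-hydroxy-1,3-bis(isobutyryloxy)propan-2-yl]-4-methoxy-5-methylphenyl (E)-2-methylbut-2-enoate | C/C=C(\C)C(=O)Oc1cc(C)c(OC)cc1C(O)(COC(=O)C(C)C)COC(=O)C(C)C
F0 | step 7 | none | none
F2 | step 2 | 1-(benzyloxy)-2-bromo-4-methoxy-5-methylbenzene | COc1cc(Br)c(OCc2ccccc2)cc1C
F3 | step 2 | [2-(benzyloxy)-5-methoxy-4-methylphenyl]lithium | COc1cc([Li])c(OCc2ccccc2)cc1C
F4 | step 2 | 5-[2-(benzyloxy)-5-methoxy-4-methylphenyl]-2,2-dimethyl-1,3-dioxan-5-ol | COc1cc(c(OCc2ccccc2)cc1C)C1(O)COC(C)(C)OC1
A1 | direct plan | 2-methylene-4-(trimethylsilyl)but-3-yn-1-ol | C[Si](C)(C)C#CC(=C)CO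
A2 | direct plan | (S)-{2-[(trimethylsilyl)ethynyl]oxiran-2-yl}methanol | C[Si](C)(C)C#C[C@]1(CO)CO1
A3 | direct plan | (R)-(2-ethynyloxiran-2-yl)methyl isobutyrate | C#C[C@]1(COC(=O)C(C)C)CO1
A4 | direct plan | pentacarbonyl[methoxy(isopropenyl)carbene]chromium | COC(C(C)=C)=[Cr](=C=O)(=C=O)(=C=O)(=C=O)=C=O
A5 | direct plan | (R)-[2-(2-hydroxy-5-methoxy-4-methylphenyl)oxiran-2-yl]methyl isobutyrate | Cc1cc(O)c(cc1OC)[C@]1(COC(=O)C(C)C)CO1
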